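# Proposed synthesis of (R)-5,7-dihydroxy-8-(1-methylpiperidin-2-yl)flavone (CNP0210320.1)

## Analysis of the target

The target is a flavone: benzo ring A is fused to the 4-pyranone ring C (O1, C2, C3, C4, C4a, C8a), C2 carries an unsubstituted phenyl ring B, C5 and C7 carry free hydroxyl groups, and C8 is bonded to C2' of a 1-methylpiperidine ring. The only stereocenter is C2', of (R) configuration (checked against the SMILES: N > aryl carbon > C3' > H). It is benzylic and alpha to nitrogen, and with no second stereocenter to relay from, it has to be set by a reagent. C2' lies ortho to O7 and O1 and para to O5, so the molecule is a phenolic Mannich base. Hot acid or base could erode the configuration through reversible heterolysis of the C2'–N bond (ortho-quinone methide pathway). Hot mineral acid can also move a C8 substituent of a 5,7-dihydroxyflavone to C6 by opening and reclosing ring C. The difficulty is threefold: C8 is a fully substituted position between two oxygens, substitution on a phloroglucinol or chrysin core does not distinguish C8 from C6 (that is, O1 from O5), and the C8–C2' bond is hindered. The strategy rests on the vicinal pair C8 (carrying C2') and C8a (carrying O1). This carbon–oxygen pair on neighbouring ring atoms corresponds to the carbonyl carbon and oxygen of 1-methylpiperidin-2-one, which already contains the whole N-methylpiperidine ring.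

## Retrosynthetic reasoning

**Target 24 to dimethyl ether 23.** The O5–CH3 and O7–CH3 bonds are cut last. Methyl ethers are carried because they should survive fluoride, butyllithium, hydrogenation, Lewis acid acylation, amide base and hot acid. O5 has to stay masked until ring C is closed, so that O1 and O5 cannot be confused. The forward step must cleave both ethers without opening ring C and without ionising the C2'–N bond.

**Flavone 23 to diketone 21, then to acetophenone 18 and benzoyl chloride 19.** Ring C is cut at O1–C2 (cyclodehydration) and at the bond between C3 and the benzoyl carbon (enolate acylation). In 18 the only free phenol is the oxygen that becomes O1, so closure of ring C can give only the 8-substituted flavone. The forward steps must acylate the methyl ketone on carbon and then dehydrate under conditions that leave C2' alone.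

**Acetophenone 18 to phenol 16.** The C4a–C4 bond is cut. The acetyl group is delivered ortho to the free phenol of 16 by O-acylation and Fries migration. The phenol chosen as O1 thereby also directs the carbon that becomes C4.

**Phenol 16 to zwitterion 14.** The C2'–H bond is cut. C2' is trigonal in 14 and becomes the stereocenter by enantioselective hydrogenation of the derived iminium salt 15. Setting the stereocenter after the bond construction frees the key step from any stereochemical demand.

**Zwitterion 14 to silyl triflate 9 and lactam 10.** C8–C2' and C8a–O1 are cut together, giving aryne 11 (released from 9) and 1-methylpiperidin-2-one 10. This is preferred to electrophilic substitution or cross-coupling at C8 because both would need a ring A in which O1, O5 and O7 are already differentiated. The insertion makes the hindered bond, marks the neighbouring oxygen as the free phenoxide, and brings in the piperidine ring with its N-methyl group in one event from achiral bulk chemicals. The forward reaction must add the lactam oxygen to the aryne carbon remote from the flanking methoxy group and then close the carbon–carbon bond faster than the aryl anion is protonated.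

**Silyl triflate 9 to carbamate 7, carbamate 3, phenol 1 and isocyanate 2.** The O–Tf and C–Si bonds are cut. Silicon is placed by carbamate-directed ortho-lithiation of 3, not by halogenation of 1, because an electrophile would have to choose between the positions ortho and para to the hydroxyl group of 1. The carbamate directs the base to the position next to itself.

## Alternatives that were turned down

**Alternative 1: ring A built by benzannulation on a pipecolic acid derivative.** Ring A is disconnected at C8–C8a, C6–C7 and C4a–C8a. The precursors are 3-ethoxycyclobut-2-en-1-one A2 and siloxyalkyne A3, which carries the piperidine and its stereocenter from (R)-pipecolic acid A4. On heating, A2 should open to a vinylketene that adds to the ynol ether. A cascade of 4π opening, 6π closure and tautomerisation should end in phenol A1.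
- For: C2' comes from the chiral pool. The three oxygens of ring A emerge differentiated (free hydroxyl for O1, silyl ether at O7, ethyl ether at O5), so the O7 group could be removed with fluoride. On both points this alternative is stronger than the chosen route, which depends on a catalyst for C2' and on BBr3 at the end.
- Against: A3 has to be made from an alpha-amino ester by ynolate chemistry under strongly basic conditions, which endangers the stereocenter it is meant to preserve. A2 and A3 are sensitive, and the thermal benzannulation must tolerate a branched, carbamate-bearing alkyne. The carbamate then has to be exchanged for N-methyl, and the whole flavone annulation still follows, so the sequence is several steps longer.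
- Comparison: the chosen route offers a four-step entry from achiral commodity chemicals to the same kind of ring A phenol (16), with N-methyl already in place.

**Alternative 2: piperidine ring formed by an auxiliary-controlled aza-Diels–Alder reaction.** The piperidine is disconnected at C2'–C3' and N–C6'. The N-tert-butanesulfinyl aldimine A6 of the ring A aldehyde and Danishefsky's diene A7 would combine under a silyl triflate Lewis acid in a Mannich–Michael sequence to give dihydropyridone A5, with the sulfur auxiliary fixing (R)-C2'.
- For: stereocontrol comes from a covalently bound auxiliary, and the diastereomers can be separated. The optical purity of C2' is therefore more dependable than from hydrogenation of 15, and here the alternative is stronger. The aryl–C2' bond is present in the aldehyde from the outset.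
- Against: the 2,4,6-trioxygenated aldimine is an electron-rich and doubly ortho-substituted, hence sluggish, electrophile. A5 carries a C4' carbonyl group and a C5'=C6' double bond that the target lacks. Conjugate reduction, deoxygenation, auxiliary removal, N-methylation and debenzylation are needed before ring C can be started, and none of these operations builds the skeleton.
- Comparison: the chosen strategy delivers the piperidine at the right oxidation level with its N-methyl group, and spends its steps on bond construction.

**Alternative 3: ring C closed by carbonylative three-component annulation.** Ring C is disconnected at C4a–C4, C4–C3 and O1–C2. Iodophenol A9, carbon monoxide A11 and phenylacetylene A10 would be joined under palladium catalysis with an amine base (carbonylative Sonogashira coupling, then 6-endo oxa-Michael closure) to give flavone A8, which is the same compound as 23.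
- For: ring C forms in one step under nearly neutral conditions, without an acetyl intermediate, strong base or hot acid. For the construction of ring C this is at least as good as steps 6 to 8 below; it saves one step and spares C2' the Lewis acid.
- Against: it does not address the hard part, the C8–C2' bond and the configuration at C2'. A9 already contains both and would have to be made from a compound such as 16 by iodination, which raises the same ortho/para question as the acetylation. The ynone intermediate can also close in the 5-exo mode to an aurone, and the basic amine and two ortho substituents crowd the site of oxidative addition.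
- Comparison: the chosen strategy spends its key step on the difficult bond. This alternative would be an endgame variant of it, not a competing solution.

Key step: step 4

Remark on the chemistry: the sense of induction of the [Ir(cod)Cl]2/(R)-SegPhos catalyst, where (R)-SegPhos is (R)-5,5'-bis(diphenylphosphino)-4,4'-bi-1,3-benzodioxole, on the hindered iminium salt 15 is assumed to give the (R)-amine. If the (S)-amine forms, (S)-SegPhos is used with no other change. Compounds 1, 2, 10 and 19 are catalogue chemicals.

## Route

Step 1
Reactants: 1 3,5-dimethoxyphenol; 2 isopropyl isocyanate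
Product: 3 3,5-dimethoxyphenyl N-isopropylcarbamate
Conditions: 2 (1.3 equiv), Et3N (0.2 equiv), CH2Cl2, rt
Reagents that add atoms: isopropyl isocyanate (2), CC(C)N=C=O
Why: Base-catalysed addition of the phenol O–H to the isocyanate (carbamoylation); the N–H carbamate is chosen because, once N-silylated, it directs ortho-lithiation and it can later be removed under mild basic conditions.

Step 2
Reactants: 3 3,5-dimethoxyphenyl N-isopropylcarbamate
Product: 7 3,5-dimethoxy-2-(trimethylsilyl)phenyl N-isopropylcarbamate, via N-silyl carbamate 4 (not isolated), via aryllithium 5 (not isolated), via bis-silyl carbamate 6 (not isolated)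
Conditions: TMSOTf (1.1 equiv), TMEDA (1.1 equiv), Et2O, 0 °C to rt; then TMEDA (2 equiv), n-BuLi (2.1 equiv), −78 °C; then TMSCl (3 equiv), −78 °C to rt; aq. NaHSO4
Reagents that add atoms: chlorotrimethylsilane, C[Si](C)(C)Cl; trimethylsilyl trifluoromethanesulfonate, C[Si](C)(C)OS(=O)(=O)C(F)(F)F (its silyl group is found only in 4 to 6)
Why: Directed ortho-metalation: transient N-silylation masks the N–H, and the carbamate then directs n-BuLi to C2, between the carbamate oxygen and a methoxy group (C2 and C6 are equivalent; the site between the two methoxy groups lacks the stronger director). At −78 °C aryllithium 5 should be silylated before an anionic Fries shift can occur, and the N–Si bond of 6 is hydrolysed on work-up.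

Step 3
Reactants: 7 3,5-dimethoxy-2-(trimethylsilyl)phenyl N-isopropylcarbamate
Product: 9 3,5-dimethoxy-2-(trimethylsilyl)phenyl trifluoromethanesulfonate, via silylphenol 8 (not isolated)
Conditions: DBU (1.5 equiv), Et2NH (1.2 equiv), MeCN, 40 °C; then PhNTf2 (1.5 equiv), rt
Reagents that add atoms: N-phenylbis(trifluoromethanesulfonimide), O=S(=O)(N(c1ccccc1)S(=O)(=O)C(F)(F)F)C(F)(F)F
Why: DBU promotes E1cB loss of isopropyl isocyanate from the N–H carbamate, diethylamine traps it as a urea, and the liberated phenoxide of 8 is triflated in the same flask by sulfonyl transfer from PhNTf2. The medium stays basic throughout, so the electron-rich aryl–silicon bond should not be protodesilylated.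

Step 4
Reactants: 9 3,5-dimethoxy-2-(trimethylsilyl)phenyl trifluoromethanesulfonate; 10 1-methylpiperidin-2-one
Product: 14 3,5-dimethoxy-2-(1-methyl-2,3,4,5-tetrahydropyridin-1-ium-6-yl)phenolate, via 3,5-dimethoxybenzyne 11 (not isolated), via O-aryl imidate zwitterion 12 (not isolated), via spiro benzoxete 13 (not isolated)
Conditions: CsF (3 equiv), neat dry 10 as solvent (about 0.1 M), 40 °C, 9 added over 6 h by syringe pump, Ar; filter, distil off 10 under high vacuum
Reagents that add atoms: 1-methylpiperidin-2-one (10), CN1CCCCC1=O
Why: Proposed new method: CsF removes the silyl group of 9 and triflate departs, giving aryne 11, whose triple bond is polarised by the inductively withdrawing methoxy group on the neighbouring carbon so that the aryne carbon remote from it (the future C8a) is the electrophilic one. The carbonyl oxygen of lactam 10, present as solvent, adds there and leaves the aryl anion of zwitterion 12 next to the methoxy group, where it is best stabilised. This anion closes on the adjacent O-aryl imidate carbon (4-exo-trig) to the spiro benzoxete 13, and strain-driven 4π electrocyclic opening of the four-membered ring gives 14, a push-pull ortho-quinone methide written as its zwitterion, with C8–C2' and C8a–O1 both formed. No ring persists and the spiro centre of 13 is lost again, so no stereocenter results and none has to be controlled. The closest known reaction type is the insertion of arynes into the C=O bond of formamides, which runs through the same benzoxete and ortho-quinone methide stages; new here is a tertiary lactam with alpha-hydrogens as the carbonyl partner. The one selectivity required is the regiochemistry of addition to the unsymmetrical aryne, and the methoxy group flanking the aryne secures it (oxygen meta, carbon ortho to it), the second methoxy group being too remote to oppose it. Neat dry 10 and slow addition of 9 keep the aryne concentration low, so that 14 is not arylated a second time and 12 finds no proton source other than its own alpha-CH2 group. The enamine-phenol tautomer of 14 may be present as well, which is harmless because both forms give the same iminium salt in step 5.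

Step 5
Reactants: 14 3,5-dimethoxy-2-(1-methyl-2,3,4,5-tetrahydropyridin-1-ium-6-yl)phenolate
Product: 16 3,5-dimethoxy-2-[(2R)-1-methylpiperidin-2-yl]phenol, via iminium chloride 15 (not isolated)
Conditions: HCl (1.05 equiv, 4 M in dioxane), CH2Cl2, 0 °C; then [Ir(cod)Cl]2 (1 mol %), (R)-SegPhos (2.2 mol %), H2 (50 bar), CH2Cl2/i-PrOH, 30 °C; aq. NaHCO3
Reagents that add atoms: none
Why: Protonation of 14 on oxygen gives the cyclic N-methyl iminium salt 15, and 2-aryl cyclic N-alkyl iminium salts are a known substrate class for asymmetric hydrogenation with iridium bisphosphine catalysts. Hydride is delivered to one face of C2' inside the chiral pocket of the iridium hydride, which sets (R)-C2' by reagent control (the ligand enantiomer decides the sense); the arene, the methyl ethers and the phenol should be inert.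

Step 6
Reactants: 16 3,5-dimethoxy-2-[(2R)-1-methylpiperidin-2-yl]phenol
Product: 18 1-[2-hydroxy-4,6-dimethoxy-3-[(2R)-1-methylpiperidin-2-yl]phenyl]ethanone, via aryl acetate 17 (not isolated)
Conditions: BF3·OEt2 (4 equiv), ClCH2CH2Cl, 0 °C; then Ac2O (1.5 equiv), rt to 50 °C; aq. NaOAc/MeOH, 50 °C
Reagents that add atoms: acetic anhydride, CC(=O)OC(C)=O
Why: BF3 is added first so that the amine is held as its Lewis acid adduct and cannot be acylated; O-acetylation to 17 and BF3-mediated Fries rearrangement should then deliver the acetyl group to C6 of the phenol (the future C4a), ortho to the oxygen, where the product is held as a difluoroboron chelate. The other free position lies between two methoxy groups, is more hindered and gives no chelate; the chelate is cleaved in the NaOAc work-up and C2' takes no part.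

Step 7
Reactants: 18 1-[2-hydroxy-4,6-dimethoxy-3-[(2R)-1-methylpiperidin-2-yl]phenyl]ethanone; 19 benzoyl chloride
Product: 21 1-[2-hydroxy-4,6-dimethoxy-3-[(2R)-1-methylpiperidin-2-yl]phenyl]-3-phenylpropane-1,3-dione, via dilithium phenoxide enolate 20 (not isolated)
Conditions: LiN(SiMe3)2 (3.5 equiv), THF, −78 to −10 °C; then 19 (1.05 equiv), −78 °C to rt; aq. NH4Cl
Reagents that add atoms: benzoyl chloride (19), O=C(Cl)c1ccccc1
Why: Direct form of the Baker–Venkataraman diketone synthesis: excess LiN(SiMe3)2 gives the phenoxide enolate 20, whose enolate carbon is benzoylated (Claisen-type acylation). Any O-benzoate formed at the hindered phenoxide would rearrange to the same diketone under the excess base, and C2' has no acidic proton.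

Step 8
Reactants: 21 1-[2-hydroxy-4,6-dimethoxy-3-[(2R)-1-methylpiperidin-2-yl]phenyl]-3-phenylpropane-1,3-dione
Product: 23 5,7-dimethoxy-8-[(2R)-1-methylpiperidin-2-yl]-2-phenylchromen-4-one, via 2-hydroxyflavanone hemiketal 22 (not isolated)
Conditions: AcOH, conc. H2SO4 (2 equiv), 80 °C; aq. NaHCO3
Reagents that add atoms: none
Why: Acid-catalysed cyclodehydration: only the phenol that is to become O1 is free (O5 is still a methyl ether), so it alone adds to the benzoyl carbonyl group to give hemiketal 22, and loss of water closes the pyranone ring C with the piperidine necessarily on C8. The protonated amine is a spectator.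

Step 9
Reactants: 23 5,7-dimethoxy-8-[(2R)-1-methylpiperidin-2-yl]-2-phenylchromen-4-one
Product: 24 5,7-dihydroxy-8-[(2R)-1-methylpiperidin-2-yl]-2-phenylchromen-4-one
Conditions: BBr3 (8 equiv), CH2Cl2, −78 °C to rt; ice water, then aq. NaHCO3 to pH 7–8
Reagents that add atoms: none
Why: Lewis acid ether cleavage: BBr3 coordinates each methoxy oxygen and bromide removes the methyl group by SN2 attack, the C5 ether first (chelation to the C4 carbonyl group) and the C7 ether with the excess of reagent at room temperature. The anhydrous, non-protic medium should not open ring C, so no shift of the substituent from C8 to C6 is expected, and the boron-bound nitrogen is a poor leaving group, which protects C2'.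

## Compound list

1 | 3,5-dimethoxyphenol | COc1cc(O)cc(OC)c1 | starting material
2 | isopropyl isocyanate | CC(C)N=C=O | starting material
3 | 3,5-dimethoxyphenyl N-isopropylcarbamate | CC(C)NC(=O)Oc1cc(OC)cc(OC)c1 | intermediate
4 | 3,5-dimethoxyphenyl N-isopropyl-N-(trimethylsilyl)carbamate (not isolated) | CC(C)N([Si](C)(C)C)C(=O)Oc1cc(OC)cc(OC)c1 | intermediate
5 | [2,4-dimethoxy-6-[isopropyl(trimethylsilyl)carbamoyloxy]phenyl]lithium (not isolated) | [Li]c1c(OC)cc(OC)cc1OC(=O)N(C(C)C)[Si](C)(C)C | intermediate
6 | 3,5-dimethoxy-2-(trimethylsilyl)phenyl N-isopropyl-N-(trimethylsilyl)carbamate (not isolated) | COc1cc(OC)c([Si](C)(C)C)c(OC(=O)N(C(C)C)[Si](C)(C)C)c1 | intermediate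
7 | 3,5-dimethoxy-2-(trimethylsilyl)phenyl N-isopropylcarbamate | COc1cc(OC)c([Si](C)(C)C)c(OC(=O)NC(C)C)c1 | intermediate
8 | 3,5-dimethoxy-2-(trimethylsilyl)phenol (present as its DBU-H phenoxide; not isolated) | COc1cc(OC)c([Si](C)(C)C)c(O)c1 | intermediate
9 | 3,5-dimethoxy-2-(trimethylsilyl)phenyl trifluoromethanesulfonate | COc1cc(OC)c([Si](C)(C)C)c(OS(=O)(=O)C(F)(F)F)c1 | intermediate
10 | 1-methylpiperidin-2-one | CN1CCCCC1=O | starting material
11 | 3,5-dimethoxybenzyne (1,2-didehydro-3,5-dimethoxybenzene; not isolated) | COC1=CC(OC)=CC#C1 | intermediate
12 | 2,4-dimethoxy-6-[(1-methyl-2,3,4,5-tetrahydropyridin-1-ium-6-yl)oxy]benzen-1-ide (O-aryl imidate zwitterion; not isolated) | C[N+]1=C(CCCC1)Oc1cc(OC)cc(OC)[c-]1 | intermediate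
13 | 3,5-dimethoxy-1'-methylspiro[benzoxete-2,2'-piperidine] (racemic; not isolated) | CN1CCCCC12Oc3cc(OC)cc(OC)c32 | intermediate
14 | 3,5-dimethoxy-2-(1-methyl-2,3,4,5-tetrahydropyridin-1-ium-6-yl)phenolate | C[N+]1=C(CCCC1)c1c([O-])cc(OC)cc1OC | intermediate
15 | 6-(2-hydroxy-4,6-dimethoxyphenyl)-1-methyl-2,3,4,5-tetrahydropyridin-1-ium chloride (not isolated) | C[N+]1=C(CCCC1)c1c(O)cc(OC)cc1OC.[Cl-] | intermediate
16 | 3,5-dimethoxy-2-[(2R)-1-methylpiperidin-2-yl]phenol | CN1CCCC[C@@H]1c1c(O)cc(OC)cc1OC | intermediate
17 | 3,5-dimethoxy-2-[(2R)-1-methylpiperidin-2-yl]phenyl acetate (not isolated) | CN1CCCC[C@@H]1c1c(OC(C)=O)cc(OC)cc1OC | intermediate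
18 | 1-[2-hydroxy-4,6-dimethoxy-3-[(2R)-1-methylpiperidin-2-yl]phenyl]ethanone | CN1CCCC[C@@H]1c1c(O)c(C(C)=O)c(OC)cc1OC | intermediate
19 | benzoyl chloride | O=C(Cl)c1ccccc1 | starting material
20 | dilithium phenoxide enolate of 18 (not isolated) | CN1CCCC[C@@H]1c1c(O[Li])c(C(=C)O[Li])c(OC)cc1OC | intermediate
21 | 1-[2-hydroxy-4,6-dimethoxy-3-[(2R)-1-methylpiperidin-2-yl]phenyl]-3-phenylpropane-1,3-dione | CN1CCCC[C@@H]1c1c(O)c(C(=O)CC(=O)c2ccccc2)c(OC)cc1OC | intermediate
22 | 2-hydroxy-5,7-dimethoxy-8-[(2R)-1-methylpiperidin-2-yl]-2-phenyl-2,3-dihydrochromen-4-one (both C2 epimers; not isolated) | CN1CCCC[C@@H]1c1c(OC)cc(OC)c2C(=O)CC(O)(c3ccccc3)Oc12 | intermediate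
23 | 5,7-dimethoxy-8-[(2R)-1-methylpiperidin-2-yl]-2-phenylchromen-4-one | CN1CCCC[C@@H]1c1c(OC)cc(OC)c2c(=O)cc(-c3ccccc3)oc12 | intermediate
24 | 5,7-dihydroxy-8-[(2R)-1-methylpiperidin-2-yl]-2-phenylchromen-4-one | CN1CCCC[C@@H]1c1c(O)cc(O)c2c(=O)cc(-c3ccccc3)oc12 | target

## Step count and least certain steps

Total: 9 steps. Longest linear sequence: 9 steps (1 to 24); the route is fully linear, and 2, 10 and 19 enter as purchased reagents.

**Step 4 (key step, proposed new method).** The most likely failure is that the aryl anion of 12 takes a proton from the alpha-CH2 group of its own imidate before it can close the four-membered ring. That would give an O-aryl ketene N,O-acetal, leading after work-up to O-arylation or, by a sigmatropic shift, to arylation at C3' instead of C2'. A second risk is further arylation of the nucleophilic product by the aryne if the aryne concentration rises. The fallback uses known organolithium chemistry and sets out from 1. The phenol is protected as 1,3-dimethoxy-5-(methoxymethoxy)benzene F1 (MOMCl, i-Pr2NEt, CH2Cl2). Directed ortho-lithiation with n-BuLi/TMEDA in THF, between the acetal oxygen and a methoxy group, gives [2,4-dimethoxy-6-(methoxymethoxy)phenyl]lithium F2. F2 adds to the carbonyl group of 10 at −78 °C to give lithium 2-[2,4-dimethoxy-6-(methoxymethoxy)phenyl]-1-methylpiperidin-2-olate F3. HCl in MeOH then dehydrates the hemiaminal and removes the acetal, and the route is rejoined at iminium chloride 15.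

**Step 5.** Slow turnover or poor facial discrimination is possible, because the aryl group of 15 has two ortho substituents and is twisted out of the iminium plane, and the free phenol may bind the metal. The sense of induction also cannot be predicted with certainty. The fallback replaces catalysis by resolution and sets out from 15. NaBH4 in MeOH should give racemic 3,5-dimethoxy-2-(1-methylpiperidin-2-yl)phenol F4. Preparative chromatography on a chiral stationary phase then separates 16 from its enantiomer, 3,5-dimethoxy-2-[(2S)-1-methylpiperidin-2-yl]phenol F5, and the route continues from 16.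

**Step 6.** Two processes threaten this step. One is acylation at the position between the two methoxy groups (para to the phenol) in competition with the ortho position. The other is partial loss of configuration by reversible heterolysis of the benzylic C2'–N bond of the boron-complexed amine, which is assisted by three donor oxygens when the mixture is warmed. The fallback avoids Lewis acid and sets out from 16. Magnesium-mediated ortho-formylation (MgCl2, Et3N, paraformaldehyde, MeCN, reflux), which is specific for the position next to the phenol, gives 2-hydroxy-4,6-dimethoxy-3-[(2R)-1-methylpiperidin-2-yl]benzaldehyde F6. MeMgBr in THF gives 2-(1-hydroxyethyl)-3,5-dimethoxy-6-[(2R)-1-methylpiperidin-2-yl]phenol F7, and MnO2 in CH2Cl2 oxidises the benzylic alcohol to 18.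

**Step 9.** Cleavage of the C7 ether may be incomplete, since it is flanked by the C8 substituent whose nitrogen binds the reagent. If warming is needed, erosion at C2' becomes possible once O7 is free and can assist C–N cleavage. The fallback separates the two cleavages by mechanism and sets out from 23. BCl3 in CH2Cl2 (−78 to 0 °C) removes only the chelated C5 methyl group and gives 5-hydroxy-7-methoxy-8-[(2R)-1-methylpiperidin-2-yl]-2-phenylchromen-4-one F8. NaSEt in DMF at about 100 °C then removes the C7 methyl group by SN2 attack under non-acidic conditions and gives 24.

## Further compounds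

F1 | step 4 | 1,3-dimethoxy-5-(methoxymethoxy)benzene | COCOc1cc(OC)cc(OC)c1
F2 | step 4 | [2,4-dimethoxy-6-(methoxymethoxy)phenyl]lithium | COCOc1cc(OC)cc(OC)c1[Li]
F3 | step 4 | lithium 2-[2,4-dimethoxy-6-(methoxymethoxy)phenyl]-1-methylpiperidin-2-olate (racemic) | CN1CCCCC1(O[Li])c1c(OC)cc(OC)cc1OCOC
F4 | step 5 | racemic 3,5-dimethoxy-2-(1-methylpiperidin-2-yl)phenol | CN1CCCCC1c1c(O)cc(OC)cc1OC
F5 | step 5 | 3,5-dimethoxy-2-[(2S)-1-methylpiperidin-2-yl]phenol | CN1CCCC[C@H]1c1c(O)cc(OC)cc1OC
F6 | step 6 | 2-hydroxy-4,6-dimethoxy-3-[(2R)-1-methylpiperidin-2-yl]benzaldehyde | CN1CCCC[C@@H]1c1c(O)c(C=O)c(OC)cc1OC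
F7 | step 6 | 2-(1-hydroxyethyl)-3,5-dimethoxy-6-[(2R)-1-methylpiperidin-2-yl]phenol (both carbinol epimers) | CN1CCCC[C@@H]1c1c(O)c(C(C)O)c(OC)cc1OC
F8 | step 9 | 5-hydroxy-7-methoxy-8-[(2R)-1-methylpiperidin-2-yl]-2-phenylchromen-4-one | CN1CCCC[C@@H]1c1c(OC)cc(O)c2c(=O)cc(-c3ccccc3)oc12
A1 | alternative 1 | tert-butyl (2R)-2-[4-ethoxy-2-hydroxy-6-(triisopropylsilyloxy)phenyl]piperidine-1-carboxylate | CC(C)(C)OC(=O)N1CCCC[C@@H]1c1c(O)cc(OCC)cc1O[Si](C(C)C)(C(C)C)C(C)C
A2 | alternative 1 | 3-ethoxycyclobut-2-en-1-one | CCOC1=CC(=O)C1
A3 | alternative 1 | tert-butyl (2R)-2-[2-(triisopropylsilyloxy)ethynyl]piperidine-1-carboxylate | CC(C)(C)OC(=O)N1CCCC[C@@H]1C#CO[Si](C(C)C)(C(C)C)C(C)C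
A4 | alternative 1 | (2R)-piperidine-2-carboxylic acid | N1CCCC[C@@H]1C(=O)O
A5 | alternative 2 | (2R)-2-[2-(benzyloxy)-4,6-dimethoxyphenyl]-1-[(R)-tert-butylsulfinyl]-2,3-dihydropyridin-4-one | CC(C)(C)[S@@](=O)N1C=CC(=O)C[C@@H]1c1c(OCc2ccccc2)cc(OC)cc1OC
A6 | alternative 2 | (R)-N-[[2-(benzyloxy)-4,6-dimethoxyphenyl]methylidene]-2-methylpropane-2-sulfinamide | CC(C)(C)[S@@](=O)/N=C/c1c(OCc2ccccc2)cc(OC)cc1OC
A7 | alternative 2 | (E)-1-methoxy-3-(trimethylsilyloxy)buta-1,3-diene | CO/C=C/C(=C)O[Si](C)(C)C
A8 | alternative 3 | 5,7-dimethoxy-8-[(2R)-1-methylpiperidin-2-yl]-2-phenylchromen-4-one (identical with 23) | CN1CCCC[C@@H]1c1c(OC)cc(OC)c2c(=O)cc(-c3ccccc3)oc12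
A9 | alternative 3 | 2-iodo-3,5-dimethoxy-6-[(2R)-1-methylpiperidin-2-yl]phenol | CN1CCCC[C@@H]1c1c(O)c(I)c(OC)cc1OC
A10 | alternative 3 | phenylacetylene | C#Cc1ccccc1
A11 | alternative 3 | carbon monoxide | [C-]#[O+]
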